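**Retrosynthetic overview**

1. Ring B is a 4-aryloxy-5-alkylresorcinol: the ether carbon B1 lies between the hydroxyl carbon B2 and the chain carbon B6, and B3 and B5 carry only hydrogen. B2–B1–B6 can therefore come from the ester carbon, the aryloxy methine and the ketone carbon of a 2-aryloxy-3-oxo ester, and B3–B4–B5 from the two methylenes and the carbonyl of a 3-oxopentanedioate.
2. Target ⇐ O-demethylation on ring A ⇐ hydrolysis and double decarboxylation at B3 and B5 ⇐ ring B diester, cut at B5–B6 and B2–B3 into the 20-membered 2-aryloxy β-keto ester and dimethyl 3-oxopentanedioate.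
3. Macrocycle ⇐ hydrogenation and ring-closing metathesis within the fourteen-carbon chain ⇐ acyclic diene, cut at the B1–O bond (phenoxide on a 2-chloro-3-oxo ester).
4. The phenol comes from 1-bromo-3,5-dimethoxybenzene and 6-bromohex-1-ene; the chloro keto ester from undec-10-enoyl chloride and Meldrum's acid.
5. Ring order: ring A is bought, the 20-membered ring is closed second, ring B is built last on the macrocycle.

Key step: step 8

Remarks on the chemistry:
- The target has no stereocentre and fourteen CH2 groups between ring A and B6. The one stereocentre on the way (the aryloxy-bearing carbon, later B1) is racemic, configurationally labile and erased when ring B aromatises; racemates 10–13 are drawn as one enantiomer.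
- The B1–O bond is made by SN2 displacement before ring closure. A macrocyclising carbenoid O–H insertion is not used, because a divalent rhodium carbenoid of a long-chain 2-diazo-3-oxo ester should insert into the chain C–H bond five atoms away faster than it meets a phenol at the end of a fifteen-carbon tether.

**Route**

Step 1
Reactants: 1 1-bromo-3,5-dimethoxybenzene; 2 6-bromohex-1-ene
Product: 4 1-(hex-5-en-1-yl)-3,5-dimethoxybenzene, via aryl Grignard reagent 3 (not isolated)
Conditions: Mg, THF, reflux; then 2, Li2CuCl4 (3 mol%), THF/NMP, 0 °C to rt
Reagents that add atoms: none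
Why: Copper-catalysed cross-coupling of an aryl Grignard reagent with a primary alkyl bromide (Kochi-type coupling) proceeds by substitution at the C–Br carbon and leaves the terminal alkene untouched.

Step 2
Reactants: 4 1-(hex-5-en-1-yl)-3,5-dimethoxybenzene
Product: 5 3-(hex-5-en-1-yl)-5-methoxyphenol
Conditions: NaSEt (3 equiv), DMF, 140 °C; aq HCl
Reagents that add atoms: none
Why: Thiolate SN2 O-demethylation of an aryl methyl ether should stop after one methyl group, because the phenoxide formed makes the ring a much poorer leaving group for a second displacement.

Step 3
Reactants: 6 undec-10-enoyl chloride; 7 Meldrum's acid (2,2-dimethyl-1,3-dioxane-4,6-dione)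
Product: 9 methyl 3-oxotridec-12-enoate, via acyl Meldrum's acid 8 (not isolated)
Conditions: pyridine, CH2Cl2, 0 °C to rt; then MeOH, reflux
Reagents that add atoms: methanol, CO
Why: C-acylation of Meldrum's acid followed by methanolysis through an acylketene, with loss of acetone and CO2, is the standard two-carbon homologation of an acid chloride to a methyl β-keto ester.

Step 4
Reactants: 9 methyl 3-oxotridec-12-enoate
Product: 10 methyl 2-chloro-3-oxotridec-12-enoate (racemic)
Conditions: NCS (1.0 equiv), Mg(ClO4)2 (10 mol%), MeCN, 0 °C to rt
Reagents that add atoms: N-chlorosuccinimide, O=C1CCC(=O)N1Cl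
Why: Electrophilic α-chlorination of the magnesium-chelated β-keto ester enol with one equivalent of NCS should give the monochloride as a racemate, while the isolated terminal alkene does not react with NCS in the absence of strong acid.

Step 5
Reactants: 5 3-(hex-5-en-1-yl)-5-methoxyphenol; 10 methyl 2-chloro-3-oxotridec-12-enoate
Product: 11 methyl 2-[3-(hex-5-en-1-yl)-5-methoxyphenoxy]-3-oxotridec-12-enoate (racemic)
Conditions: K2CO3, acetone, reflux
Reagents that add atoms: none
Why: Williamson ether synthesis by SN2 attack of the phenoxide on the chloride-bearing carbon activated by two carbonyl groups is the classical access to 2-aryloxy-3-oxo esters; the new stereocentre is racemic and labile.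

Step 6
Reactants: 11 methyl 2-[3-(hex-5-en-1-yl)-5-methoxyphenoxy]-3-oxotridec-12-enoate
Product: 12 20-membered macrocyclic alkene (11 with the two terminal CH2 groups lost and the chains joined by CH=CH; E/Z mixture; racemic)
Conditions: second-generation Grubbs catalyst RuCl2(=CHPh)(H2IMes)(PCy3) (5 mol%), CH2Cl2 (2 mM), 40 °C
Reagents that add atoms: none
Why: Ring-closing metathesis of two unhindered terminal alkenes at high dilution is driven by loss of ethene and closes large flexible rings reliably; the alkene geometry is irrelevant because it is hydrogenated next.

Step 7
Reactants: 12 20-membered macrocyclic alkene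
Product: 13 20-membered 2-aryloxy β-keto ester (ring made of the C1–C2–C3 arc of ring A, the ether oxygen, the methine CH(CO2Me), the ketone carbon and fourteen CH2 groups; OMe on C5 of ring A; racemic)
Conditions: H2 (1 atm), Pd/C, EtOAc, rt
Reagents that add atoms: none
Why: Heterogeneous catalytic hydrogenation saturates the disubstituted alkene, while the aryl ether, ketone and ester are inert at ambient pressure and temperature.

Step 8
Reactants: 13 20-membered 2-aryloxy β-keto ester; 14 dimethyl 3-oxopentanedioate
Product: 16 macrocyclic ring B diester (ring B: B1 O-aryl; B2 OH; B3 CO2Me; B4 OH; B5 CO2Me; B6 chain), via Knoevenagel alkylidene 15 (not isolated)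
Conditions: NaOMe (1.5 equiv in two portions), MeOH/THF, 65 °C, 14 (2 equiv) added slowly over several hours; then aq HCl
Reagents that add atoms: none
Why: The sodium enolate of 14 adds through one methylene to the ketone carbon of neutral 13 and the aldol loses water (Knoevenagel condensation), which forms B5–B6 and gives alkylidene 15, whose double-bond geometry can equilibrate through the dienolate made by removing the acidic proton on the aryloxy carbon. The second methylene, again as its enolate, then attacks the ester carbonyl (B2) in a 6-exo-trig Claisen (Dieckmann-type) closure that forms B2–B3 with loss of methoxide, and enolisation with loss of the B1 proton aromatises ring B, which makes the reversible aldol stage irreversible overall. The closest known reaction type is the alkoxide-mediated [3+3] aldol–Claisen cyclocondensation of 3-oxopentanedioates with β-keto esters to 2,4-dihydroxyisophthalates, of which the self-condensation of the ketodiester is the prototype, together with [3+3] annulations of 2-aryloxy-1,3-dicarbonyl compounds to diaryl ethers. No stereocentre is formed; the racemic centre of 13 becomes the sp2 carbon B1. Orientation is fixed because the dinucleophile is symmetric and only the ketone can lose water while only the ester can lose methoxide, so the chain can end up only on B6 and the hydroxyl only on B2. The selectivity to be won is cross-condensation over self-condensation of 14 and over dead-end enolisation of 13, which is addressed by adding 14 slowly to 13 holding about one equivalent of base, so that proton exchange keeps pairing neutral 13 with the enolate of 14 while free 14 stays dilute.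

Step 9
Reactants: 16 macrocyclic ring B diester
Product: 18 ring A mono-methyl ether of the target (ring B: B2 OH; B4 OH; B3 and B5 H), via diacid 17 (not isolated)
Conditions: KOH (excess), H2O/dioxane, reflux, N2; then aq HCl to pH 1, reflux
Reagents that add atoms: none
Why: Saponification of both esters gives a 2,4-dihydroxyisophthalic acid whose carboxyl groups sit ortho and para to hydroxyls, so that acid-promoted ipso-protonation and loss of CO2 (protodecarboxylation of resorcylic acids) should clear B3 and B5.

Step 10
Reactants: 18 ring A mono-methyl ether of the target
Product: 19 target CNP0173380.0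
Conditions: BBr3, CH2Cl2, −78 °C to rt; then H2O
Reagents that add atoms: none
Why: Lewis-acid O-demethylation with BBr3 cleaves the aryl methyl ether by bromide attack on the methyl group of the boron-complexed ether and leaves the diaryl ether intact.

**Compound list**

1 | 1-bromo-3,5-dimethoxybenzene | COc1cc(Br)cc(OC)c1 | starting material
2 | 6-bromohex-1-ene | C=CCCCCBr | starting material
3 | (3,5-dimethoxyphenyl)magnesium bromide | COc1cc(OC)cc([Mg]Br)c1 | intermediate
4 | 1-(hex-5-en-1-yl)-3,5-dimethoxybenzene | C=CCCCCc1cc(OC)cc(OC)c1 | intermediate
5 | 3-(hex-5-en-1-yl)-5-methoxyphenol | C=CCCCCc1cc(O)cc(OC)c1 | intermediate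
6 | undec-10-enoyl chloride | C=CCCCCCCCCC(Cl)=O | starting material
7 | Meldrum's acid (2,2-dimethyl-1,3-dioxane-4,6-dione) | CC1(C)OC(=O)CC(=O)O1 | starting material
8 | 5-(1-hydroxyundec-10-en-1-ylidene)-2,2-dimethyl-1,3-dioxane-4,6-dione (acyl Meldrum's acid, enol form) | C=CCCCCCCCCC(O)=C1C(=O)OC(C)(C)OC1=O | intermediate
9 | methyl 3-oxotridec-12-enoate | C=CCCCCCCCCC(=O)CC(=O)OC | intermediate
10 | methyl 2-chloro-3-oxotridec-12-enoate (racemic; one enantiomer drawn) | C=CCCCCCCCCC(=O)[C@@H](Cl)C(=O)OC | intermediate
11 | methyl 2-[3-(hex-5-en-1-yl)-5-methoxyphenoxy]-3-oxotridec-12-enoate (racemic; one enantiomer drawn) | C=CCCCCCCCCC(=O)[C@H](Oc1cc(OC)cc(CCCCC=C)c1)C(=O)OC | intermediate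
12 | 20-membered macrocyclic alkene: methyl ester on the aryloxy methine, adjacent ring ketone, CH=CH between the fourth and fifth chain carbons counted from ring A (E/Z mixture; racemic; one enantiomer drawn) | COC(=O)[C@H]1Oc2cc(OC)cc(c2)CCCCC=CCCCCCCCCC1=O | intermediate
13 | 20-membered 2-aryloxy β-keto ester: methine CH(CO2Me) bonded to the ether oxygen on C1 of ring A and to the ring ketone; ketone joined through fourteen CH2 groups to C3 of ring A; OMe on C5 of ring A (racemic and configurationally labile; one enantiomer drawn) | COC(=O)[C@H]1Oc2cc(OC)cc(c2)CCCCCCCCCCCCCCC1=O | intermediate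
14 | dimethyl 3-oxopentanedioate | COC(=O)CC(=O)CC(=O)OC | starting material
15 | Knoevenagel alkylidene: former ketone carbon of 13 doubly bonded to C2 of the ketodiester (racemic; alkene geometry undefined) | COC(=O)CC(=O)C(C(=O)OC)=C1CCCCCCCCCCCCCCc2cc(OC)cc(c2)OC1C(=O)OC | intermediate
16 | macrocyclic ring B diester: ring B with B1 O-aryl, B2 OH, B3 CO2Me, B4 OH, B5 CO2Me, B6 chain; ring A with OMe | COC(=O)c1c(O)c(C(=O)OC)c2c(Oc3cc(OC)cc(c3)CCCCCCCCCCCCCC2)c1O | intermediate
17 | macrocyclic ring B diacid (16 with both esters as CO2H) | OC(=O)c1c(O)c(C(=O)O)c2c(Oc3cc(OC)cc(c3)CCCCCCCCCCCCCC2)c1O | intermediate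
18 | ring A mono-methyl ether of the target | COc1cc2cc(c1)Oc1c(O)cc(O)cc1CCCCCCCCCCCCCC2 | intermediate
19 | CNP0173380.0: 20-membered diaryl ether macrocycle, ring A 1,3,5-substituted (OH, chain, O-aryl), ring B with B1 O-aryl, B2 OH, B4 OH, B6 chain, fourteen CH2 groups between ring A and B6 | Oc1cc2cc(c1)Oc1c(O)cc(O)cc1CCCCCCCCCCCCCC2 | target

**Step count**

Total: 10 steps. Longest linear sequence: 8 steps (steps 1, 2, 5, 6, 7, 8, 9, 10; the branch through steps 3 and 4 is equally long).

**Steps most likely to fail**

Step 8 (key step). The ketodiester may condense with itself faster than with the hindered ring ketone. Compound 13 may sit as its unreactive enolate, or be opened by methoxide in a retro-Claisen cleavage. In that case ring B is brought in preformed and the diaryl ether is made by Ullmann coupling. This fallback sets out from Grignard reagent 3 and phenol 5 and comes back to the route at target 19. Reagent 3 is coupled with 10-bromodec-1-ene (C=CCCCCCCCCBr; Li2CuCl4 cat., THF/NMP) to give 1-(dec-9-en-1-yl)-3,5-dimethoxybenzene F1. Iodination with N-iodosuccinimide in MeCN should take place at the ring position between the chain and a methoxy group (para to the other methoxy) and give 1-(dec-9-en-1-yl)-2-iodo-3,5-dimethoxybenzene F2. Ullmann-type O-arylation of 5 with F2 (copper monoiodide, picolinic acid, K3PO4, DMSO, 90 °C; a copper catalyst is chosen so that the terminal alkenes cannot enter a Heck reaction) gives the diaryl ether diene F3. Ring-closing metathesis at high dilution with the second-generation Grubbs catalyst gives the 20-membered diaryl ether cycloalkene F4. Hydrogenation over Pd/C gives the trimethyl ether of the target F5, and BBr3 removes all three methyl groups to give 19.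

Step 6. Intermolecular metathesis may outrun ring closure and give oligomers, and the ruthenium carbene may be slowed by chelation to the enolised β-dicarbonyl unit. The order of the two bond formations is then reversed, so that the chain is joined first and the ring is closed at the ether bond. This fallback sets out from 5 and 10 and comes back at 12. Cross-metathesis of 5 with an excess of 10 (second-generation Grubbs catalyst, CH2Cl2, 40 °C, concentrated) gives open-chain methyl 2-chloro-17-(3-hydroxy-5-methoxyphenyl)-3-oxoheptadec-12-enoate F6 as an E/Z mixture. Slow addition of F6 to Cs2CO3 in MeCN at 60 °C (final concentration about 1 mM) closes the ring by intramolecular Williamson etherification and gives 12.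

Step 5. The ambident phenoxide may be alkylated on carbon, chlorine may be transferred to the electron-rich phenol ring, or the chloro keto ester may self-condense under base. The ether bond is then formed by carbenoid O–H insertion in place of substitution. This fallback sets out from 9 and comes back at 11. Regitz diazo transfer (4-acetamidobenzenesulfonyl azide, Et3N, MeCN) gives methyl 2-diazo-3-oxotridec-12-enoate F7. Slow addition of F7 to an excess of phenol 5 and Rh2(OAc)4 (1 mol%) in benzene at 80 °C should give 11 by intermolecular O–H insertion, since the phenol is present at high concentration and can compete with insertion into the chain.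

**Further compounds**

F1 | step 8 | 1-(dec-9-en-1-yl)-3,5-dimethoxybenzene | C=CCCCCCCCCc1cc(OC)cc(OC)c1
F2 | step 8 | 1-(dec-9-en-1-yl)-2-iodo-3,5-dimethoxybenzene | C=CCCCCCCCCc1cc(OC)cc(OC)c1I
F3 | step 8 | 1-(dec-9-en-1-yl)-2-[3-(hex-5-en-1-yl)-5-methoxyphenoxy]-3,5-dimethoxybenzene | C=CCCCCCCCCc1cc(OC)cc(OC)c1Oc1cc(OC)cc(CCCCC=C)c1
F4 | step 8 | 20-membered diaryl ether cycloalkene, trimethyl ether (E/Z mixture; CH=CH between the fourth and fifth chain carbons counted from ring A) | COc1cc2cc(c1)Oc1c(OC)cc(OC)cc1CCCCCCCCC=CCCCC2
F5 | step 8 | trimethyl ether of the target | COc1cc2cc(c1)Oc1c(OC)cc(OC)cc1CCCCCCCCCCCCCC2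
F6 | step 6 | methyl 2-chloro-17-(3-hydroxy-5-methoxyphenyl)-3-oxoheptadec-12-enoate (E/Z mixture; racemic) | COC(=O)C(Cl)C(=O)CCCCCCCCC=CCCCCc1cc(O)cc(OC)c1
F7 | step 5 | methyl 2-diazo-3-oxotridec-12-enoate | C=CCCCCCCCCC(=O)C(=[N+]=[N-])C(=O)OC
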